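# Proposed synthesis of quercetin 3,4',7-trisulfate by thermal aroylketene annulation of unprotected phloroglucinol

**Numbering used throughout.** 1 2-(benzyloxy)phenol; 2 its 4-bromo derivative; 3 the triisopropylsilyl ether of 2; 4 the aryllithium from 3; 5 the benzoic acid; 6 its acyl imidazolide; 7 the aroylmalonate half-ester; 8 the beta-keto ester; 9 dibenzoyl peroxide; 10 the 2-benzoyloxy beta-keto ester; 11 phloroglucinol; 12 the aroyl(benzoyloxy)ketene; 13 the C-acylphloroglucinol triketone; 14 the flavonol 3-benzoate; 15 the debenzoylated silyl ether; 16 3'-O-benzylquercetin; 17 its 3,4',7-trisulfate; 18 the target.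

**Remark on the chemistry.** 17 and 18 are drawn and named as free tris(hydrogen sulfates), as the target is. They would be made, purified and stored as salts (triethylammonium for 17, potassium for 18 after cation exchange). The free-acid form of 18 would be generated only in cold dilute solution on an H+ resin.

## Analysis of the target

Target 18 is a flavonol, a 2-aryl-3-oxy-4H-chromen-4-one. Benzo ring A (C4a to C8a) is fused to gamma-pyrone ring C (O1, C2, C3, C4), and C2 carries the catechol-derived ring B. There is no stereocentre and no stereogenic double bond, so the whole problem is connectivity and telling five oxygens apart. O3, O7 and O4' are sulfate monoesters, while O5 and O3' are free. O3' and O4' are neighbours on ring B with nearly equal reactivity, so this pair must be differentiated from the first step and not by reagent control at the end. The sulfate monoesters are the sensitive groups: acid solvolyses them, and every compound that carries them is a water-soluble polyanion that cannot be purified on silica. They must therefore enter late and be followed only by a neutral step. The polyphenol that precedes sulfation is readily oxidised by air in base. Two features make the task tractable. First, 5-OH is held in a six-membered hydrogen bond to the C4 carbonyl and is by far the least nucleophilic hydroxyl, so it protects itself. Second, ring A carries oxygen at C5, C7 and C8a in a 1,3,5 relationship, which is the pattern of phloroglucinol 11, a threefold symmetric triol. In 11 every adjacent C–H/C–OH pair is equivalent, so any one pair can supply C4a and O1 without protection or regiochemical ambiguity, and the other two hydroxyls become 5-OH and 7-OH. The strategy rests on this.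

## Retrosynthetic reasoning

**18 to 17.** The last bond cut is the O3'–CH2 bond of a benzyl ether. Only O3' needs a group that survives sulfation, and it must then come off without acid, base or heat, none of which the three S–O esters tolerate. A benzyl ether removed by hydrogenolysis meets this requirement, and it lets 17 be sulfated with no concern for ring B regiochemistry.

**17 to 16.** The three O–S bonds at O3, O7 and O4' are cut together. One operation suffices because the two oxygens that must stay free are already secured: O3' is benzylated and O5 is chelated to the C4 carbonyl. The forward reaction must go to completion at O3, the most hindered site, and stop short of O5.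

**16 to 14.** The free O3 and O4' of 16 are traced back to a benzoate and a triisopropylsilyl ether. The benzoate is the form in which the alpha-oxygen can be carried through the ring-forming step. The silyl ether is what distinguishes O4' from O3' throughout. Both are removed by nucleophiles that leave the benzyl ether untouched. Because both leave in the same operation, any wandering of acyl or silyl groups among the phenolic oxygens during the hot key step is corrected here.

**14 to 10 and 11.** Ring C is opened at C4–C4a and at O1–C2. This cut leaves ring A as the unprotected, symmetric triol 11. It gathers every differentiated oxygen (O3, O3', O4') in one acyclic partner, 10, which already stands at the oxidation level of the flavonol. No later oxidation at C3 or dehydrogenation across C2–C3 is needed, and ring A needs no protecting groups. The forward reaction must make the ester carbon of 10 acylate a ring carbon of 11, have an adjacent hydroxyl attack the ketone, and eliminate the ester alcohol and then undergo dehydration.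

**10 to 8 and 9.** The C–O bond at the alpha-carbon is cut. Forward, the nucleophilic central carbon of 8 takes a benzoyloxy group from the peroxide 9. The oxygen thus arrives already acylated, in one step and without a separate hydroxylation.

**8 to 5.** The bond between the aroyl carbon and the methylene carbon is cut. Forward, the acid is activated (as 6) and condensed with a two-carbon ester enolate equivalent that carries a sacrificial carboxylate (giving 7), which is then lost by decarboxylation. This avoids strong base and self-condensation.

**5 to 3 to 2 to 1.** The aryl–carboxyl bond is cut (forward: halogen–metal exchange to 4 and carboxylation), then the O–Si bond, then the C–Br bond. The ring B pattern is fixed at the outset. Bromination of 1 para to its free hydroxyl places the future C1' para to the oxygen that becomes O4'. The benzyl group already present in 1 marks O3'.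

## Alternatives that were turned down

**Alternative 1: ring A by Claisen folding of a masked polyketide.** The disconnection is C4a–C8a inside ring A. In the forward step Mg(OMe)2 in methanol would open the lactone of 6-[(3Z)-4-(3-benzyloxy-4-methoxymethoxyphenyl)-3-(methoxymethoxy)-2-oxobut-3-en-1-yl]-4-hydroxy-2H-pyran-2-one A1 to a 3,5,7-trioxo ester. Its C6 methylene would then attack the ester carbonyl to give (Z)-3-(3-benzyloxy-4-methoxymethoxyphenyl)-2-(methoxymethoxy)-1-(2,4,6-trihydroxyphenyl)prop-2-en-1-one A2.
- For it: the step is biomimetic and runs near room temperature. It delivers an acylphloroglucinol with all ring A hydroxyls free and O3 already in place. No protecting group is exposed to heat, and a second annulation is impossible. On mildness it is stronger than the chosen route.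
- Against it: it spends its effort building the one part of the target that can be bought as a finished benzene ring. A1 must first be assembled by several steps of polyketide-type C-acylation. The polycarbonyl chain can also fold by aldol condensation rather than Claisen condensation, so the cyclisation mode needs control. A2 still has ring C open. Closing it needs a 6-endo oxa-Michael addition and then a dehydrogenation, followed by acidic acetal removal, before sulfation can begin.
- Comparison: the chosen route forms ring C directly at the correct oxidation level from 11 and 10 in one step and is shorter by several steps. It accepts a harsh key step in exchange.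

**Alternative 2: carbene-catalysed cross-benzoin forming C3–C4.** The disconnection is C3–C4. The dialdehyde 2-[1-(3-benzyloxy-4-methoxymethoxyphenyl)-2-oxoethoxy]-4,6-bis(methoxymethoxy)benzaldehyde A3 would be treated with 3-benzyl-5-(2-hydroxyethyl)-4-methylthiazolium chloride and triethylamine. The aromatic formyl group would become the acyl anion equivalent and add to the aliphatic one, giving trans-2-(3-benzyloxy-4-methoxymethoxyphenyl)-3-hydroxy-5,7-bis(methoxymethoxy)chroman-4-one A4 (racemic).
- For it: the C–C bond formation is catalytic and mild. O3 is generated directly from an aldehyde. Ring A is fully regiodefined and protected, which eases purification. These are real advantages over a melt at above 200 °C.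
- Against it: the acyl donor must be the hindered, electron-rich 2,6-dioxygenated aromatic aldehyde, whereas the carbene adds more readily to the aliphatic aldehyde. That aldehyde is alpha-aryloxy-substituted, and its carbene adduct can expel the ring A phenoxide, cleaving the O1–C2 bond already made. A3 is also highly enolisable and fragile. The step creates two stereocentres (C2, C3) that the target lacks, so an oxidation to the flavonol must follow. Ring A has to be formylated and selectively protected, which discards the symmetry of the triol.
- Comparison: the chosen route creates no stereocentre that must be destroyed, needs no oxidation-state adjustment, and uses ring A unprotected. It is shorter and has no chemoselectivity question between two aldehydes.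

**Alternative 3: iodocyclisation of an aryl ynone with ether cleavage.** The disconnection is O1–C2, with a C3–I bond formed at the same time. ICl would activate the alkyne of 1-[2,6-bis(benzyloxy)-4-(methoxymethoxy)phenyl]-3-(3-benzyloxy-4-methoxymethoxyphenyl)prop-2-yn-1-one A5. An ortho benzyloxy oxygen would attack C2 in a 6-endo-dig closure and lose its benzyl group, giving 5-benzyloxy-2-(3-benzyloxy-4-methoxymethoxyphenyl)-3-iodo-7-(methoxymethoxy)chromen-4-one A6.
- For it: this is the most dependable key step of the four, at low temperature and with a convergent ynone assembly. The two ortho ethers of A5 are equivalent, so there is no regiochemical issue. O5 stays benzylated through sulfation and is released in the same final hydrogenolysis as O3'. Exclusion of O5 sulfation is therefore absolute, where the chosen route relies on chelation.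
- Against it: C3 emerges as an iodide, not an oxygen. A further carbon–iodine to carbon–oxygen exchange is needed on a hindered position between a carbonyl and an aryl group. ICl is a strong electrophile and can iodinate the trialkoxy ring A and ring B. The acetals must survive the acid formed. Ring A needs a two-benzyl, one-acetal oxygen pattern plus an acyl group, which costs several steps from the triol.
- Comparison: the estimated length is clearly greater than nine steps. The chosen route offers O3 already installed, an unprotected ring A and the shortest sequence, and it concentrates the risk in one step.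

Key step: step 6

## Route

Step 1
Reactants: 1 2-(benzyloxy)phenol
Product: 2 2-(benzyloxy)-4-bromophenol
Conditions: NBS (1.0 equiv), MeCN, −10 → 0 °C, dark
Reagents that add atoms: N-bromosuccinimide, O=C1CCC(=O)N1Br
Why: Electrophilic aromatic bromination; the free hydroxyl is a stronger para director than the benzyl ether, so bromine should enter C4, para to OH, which sets the future C1' para to the future O4'. Low temperature and one equivalent limit ortho- and dibromination.

Step 2
Reactants: 2 2-(benzyloxy)-4-bromophenol
Product: 3 [2-(benzyloxy)-4-bromophenoxy]tri(propan-2-yl)silane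
Conditions: TIPSCl, imidazole, DMF, rt
Reagents that add atoms: chlorotri(propan-2-yl)silane (TIPSCl), CC(C)[Si](Cl)(C(C)C)C(C)C
Why: Silyl ether formation from a phenol with a silyl chloride and imidazole; the bulky triisopropylsilyl group is chosen because it should tolerate the aryllithium, the enolate and the hot melt of later steps and is still cleaved in the presence of the benzyl ether.

Step 3
Reactants: 3 [2-(benzyloxy)-4-bromophenoxy]tri(propan-2-yl)silane
Product: 5 3-(benzyloxy)-4-[(triisopropylsilyl)oxy]benzoic acid, via aryllithium 4 (not isolated)
Conditions: n-BuLi, THF, −78 °C; CO2 (g), −78 °C → rt; 1 M HCl to pH 3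
Reagents that add atoms: carbon dioxide, O=C=O; n-butyllithium, [Li]CCCC (lithium only in 4)
Why: Bromine–lithium exchange at −78 °C is faster than benzylic deprotonation or attack at silicon, and lithium para to the silyloxy group cannot trigger an O-to-C silyl shift. Carboxylation of aryllithium 4 then gives the acid.

Step 4
Reactants: 5 3-(benzyloxy)-4-[(triisopropylsilyl)oxy]benzoic acid
Product: 8 ethyl 3-{3-(benzyloxy)-4-[(triisopropylsilyl)oxy]phenyl}-3-oxopropanoate, via acyl imidazolide 6 (not isolated), via aroylmalonate half-ester 7 (not isolated)
Conditions: CDI, THF, rt; Mg(O2CCH2CO2Et)2, THF, rt → 45 °C; cold 1 M HCl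
Reagents that add atoms: magnesium bis(3-ethoxy-3-oxopropanoate), CCOC(=O)CC(=O)[O-].CCOC(=O)CC(=O)[O-].[Mg+2]; 1,1'-carbonyldiimidazole, O=C(n1ccnc1)n1ccnc1 (atoms only in 6)
Why: Masamune homologation (decarboxylative Claisen condensation): imidazolide 6 C-acylates the magnesium chelate of the malonate half-ester under near-neutral conditions, and acylmalonate 7 loses carbon dioxide on acidic work-up. Neither the silyl ether nor the benzyl ether is affected.

Step 5
Reactants: 8 ethyl 3-{3-(benzyloxy)-4-[(triisopropylsilyl)oxy]phenyl}-3-oxopropanoate; 9 dibenzoyl peroxide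
Product: 10 ethyl 2-(benzoyloxy)-3-{3-(benzyloxy)-4-[(triisopropylsilyl)oxy]phenyl}-3-oxopropanoate (racemic)
Conditions: NaH (1.0 equiv), THF, 0 °C; enolate added to 9 in THF, 0 °C → rt
Reagents that add atoms: none
Why: Electrophilic alpha-benzoyloxylation of a 1,3-dicarbonyl enolate: the sodium enolate of 8 attacks the O–O bond of 9 at oxygen and benzoate leaves. Adding the enolate to the peroxide should hold back a second oxidation. The new stereocentre forms racemic and is enolisable, which is irrelevant because it becomes sp2 C3.

Step 6
Reactants: 10 ethyl 2-(benzoyloxy)-3-{3-(benzyloxy)-4-[(triisopropylsilyl)oxy]phenyl}-3-oxopropanoate (racemic); 11 phloroglucinol (benzene-1,3,5-triol, anhydrous)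
Product: 14 2-{3-(benzyloxy)-4-[(triisopropylsilyl)oxy]phenyl}-5,7-dihydroxy-4-oxo-4H-chromen-3-yl benzoate, via aroylketene 12 (not isolated), via C-acylphloroglucinol triketone 13 (not isolated)
Conditions: 11 (2 equiv), neat melt (or minimal Ph2O), 200 → 240 °C, argon sweep, until ethanol evolution stops (or microwave, minutes)
Reagents that add atoms: none
Why: This is the Mentzer pyrone synthesis, the acid-free thermal condensation of a phenol with an aroylacetate, applied to an alpha-benzoyloxy aroylacetate. The enol of 10 loses ethanol through a six-membered transition state to give ketene 12, whose ketene carbon acylates a ring carbon of 11, directly or by O-acylation and thermal acyl shift, to give triketone 13 and with it the C4–C4a bond. A hydroxyl ortho to the new acyl group then adds to the ring B ketone (6-exo-trig) and the hemiketal loses water, which forms O1–C2 and closes ring C as the aromatic gamma-pyrone; sweeping out ethanol and water drives both stages. No stereocentre is formed, and the enolisable one of 10 becomes sp2 C3. A chromone and not a coumarin should result because no acid is present: the ester carbon reacts with carbon as the ketene and leaves the ketone for oxygen, whereas acid (Pechmann conditions) would make the ketone the carbon electrophile. Regiochemistry on ring A needs no control because the three C–H/C–OH pairs of 11 are equivalent, the two hydroxyls left over appearing as 5-OH and 7-OH, and a second annulation is held back by the excess of 11 and by the deactivating, hydrogen-bonded acyl group on the product. The benzoate has to stay on C3 rather than be displaced by the ortho hydroxyl (5-exo-tet), which fast reversible carbonyl addition and irreversible aromatising dehydration should favour; benzoyl or silyl groups that move between phenolic oxygens in the melt do no harm because step 7 removes both.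

Step 7
Reactants: 14 2-{3-(benzyloxy)-4-[(triisopropylsilyl)oxy]phenyl}-5,7-dihydroxy-4-oxo-4H-chromen-3-yl benzoate
Product: 16 2-[3-(benzyloxy)-4-hydroxyphenyl]-3,5,7-trihydroxy-4H-chromen-4-one, via silyl ether triol 15 (not isolated)
Conditions: K2CO3, MeOH/THF (degassed), 0 °C → rt, Ar; then Bu4NF, rt; 1 M HCl to pH 4
Reagents that add atoms: none
Why: Base-mediated methanolysis of the activated enol benzoate, then fluoride cleavage of the aryl silyl ether. The two are run in one flask because carbonate in methanol already attacks the silyl ether of so acidic a phenol, and both paths converge on 16. The benzyl ether is inert, and air is excluded because the flavonol phenoxide is readily autoxidised.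

Step 8
Reactants: 16 2-[3-(benzyloxy)-4-hydroxyphenyl]-3,5,7-trihydroxy-4H-chromen-4-one
Product: 17 2-[3-(benzyloxy)-4-(sulfooxy)phenyl]-5-hydroxy-4-oxo-4H-chromene-3,7-diyl bis(hydrogen sulfate)
Conditions: SO3·NMe3 (excess), Et3N, DMF, 60 °C, Ar; Sephadex LH-20 (MeOH/H2O)
Reagents that add atoms: sulfur trioxide–trimethylamine complex, C[N+](C)(C)S(=O)(=O)[O-]
Why: O-Sulfation of phenols with a sulfur trioxide–amine complex; the 7-, 4'- and 3-hydroxyls should react, while 5-OH, hydrogen-bonded to the C4 carbonyl, is not sulfated under these conditions and O3' is blocked as the benzyl ether. The excess of reagent drives the hindered 3-position to completion.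

Step 9
Reactants: 17 2-[3-(benzyloxy)-4-(sulfooxy)phenyl]-5-hydroxy-4-oxo-4H-chromene-3,7-diyl bis(hydrogen sulfate)
Product: 18 2-[3-hydroxy-4-(sulfooxy)phenyl]-5-hydroxy-4-oxo-4H-chromene-3,7-diyl bis(hydrogen sulfate) (quercetin 3,4',7-trisulfate)
Conditions: H2 (1 atm), Pd/C (10% palladium on carbon), MeOH/H2O, rt
Reagents that add atoms: none
Why: Catalytic hydrogenolysis of a benzyl aryl ether; aryl sulfate monoester salts are stable to hydrogen over palladium and the pyrone double bond of a flavonol is not reduced under these conditions, so only the 3'-O–CH2Ph bond should be cut.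

## Compound list

1 | 2-(benzyloxy)phenol | Oc1ccccc1OCc1ccccc1 | starting material
2 | 2-(benzyloxy)-4-bromophenol | Oc1ccc(Br)cc1OCc1ccccc1 | intermediate
3 | [2-(benzyloxy)-4-bromophenoxy]tri(propan-2-yl)silane | CC(C)[Si](Oc1ccc(Br)cc1OCc1ccccc1)(C(C)C)C(C)C | intermediate
4 | {3-(benzyloxy)-4-[(triisopropylsilyl)oxy]phenyl}lithium (not isolated) | [Li]c1ccc(O[Si](C(C)C)(C(C)C)C(C)C)c(OCc2ccccc2)c1 | intermediate
5 | 3-(benzyloxy)-4-[(triisopropylsilyl)oxy]benzoic acid | O=C(O)c1ccc(O[Si](C(C)C)(C(C)C)C(C)C)c(OCc2ccccc2)c1 | intermediate
6 | {3-(benzyloxy)-4-[(triisopropylsilyl)oxy]phenyl}(1H-imidazol-1-yl)methanone (not isolated) | O=C(c1ccc(O[Si](C(C)C)(C(C)C)C(C)C)c(OCc2ccccc2)c1)n1ccnc1 | intermediate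
7 | 3-{3-(benzyloxy)-4-[(triisopropylsilyl)oxy]phenyl}-2-(ethoxycarbonyl)-3-oxopropanoic acid, present as its magnesium carboxylate (racemic, not isolated) | CCOC(=O)C(C(=O)O)C(=O)c1ccc(O[Si](C(C)C)(C(C)C)C(C)C)c(OCc2ccccc2)c1 | intermediate
8 | ethyl 3-{3-(benzyloxy)-4-[(triisopropylsilyl)oxy]phenyl}-3-oxopropanoate | CCOC(=O)CC(=O)c1ccc(O[Si](C(C)C)(C(C)C)C(C)C)c(OCc2ccccc2)c1 | intermediate
9 | dibenzoyl peroxide | O=C(OOC(=O)c1ccccc1)c1ccccc1 | starting material
10 | ethyl 2-(benzoyloxy)-3-{3-(benzyloxy)-4-[(triisopropylsilyl)oxy]phenyl}-3-oxopropanoate (racemic, enolisable) | CCOC(=O)C(OC(=O)c1ccccc1)C(=O)c1ccc(O[Si](C(C)C)(C(C)C)C(C)C)c(OCc2ccccc2)c1 | intermediate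
11 | phloroglucinol (benzene-1,3,5-triol) | Oc1cc(O)cc(O)c1 | starting material
12 | 1-{3-(benzyloxy)-4-[(triisopropylsilyl)oxy]phenyl}-1,3-dioxoprop-2-en-2-yl benzoate, the aroyl(benzoyloxy)ketene (not isolated) | O=C=C(OC(=O)c1ccccc1)C(=O)c1ccc(O[Si](C(C)C)(C(C)C)C(C)C)c(OCc2ccccc2)c1 | intermediate
13 | 1-{3-(benzyloxy)-4-[(triisopropylsilyl)oxy]phenyl}-1,3-dioxo-3-(2,4,6-trihydroxyphenyl)propan-2-yl benzoate (racemic, not isolated) | O=C(c1c(O)cc(O)cc1O)C(OC(=O)c1ccccc1)C(=O)c1ccc(O[Si](C(C)C)(C(C)C)C(C)C)c(OCc2ccccc2)c1 | intermediate
14 | 2-{3-(benzyloxy)-4-[(triisopropylsilyl)oxy]phenyl}-5,7-dihydroxy-4-oxo-4H-chromen-3-yl benzoate | O=C(Oc1c(-c2ccc(O[Si](C(C)C)(C(C)C)C(C)C)c(OCc3ccccc3)c2)oc2cc(O)cc(O)c2c1=O)c1ccccc1 | intermediate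
15 | 2-{3-(benzyloxy)-4-[(triisopropylsilyl)oxy]phenyl}-3,5,7-trihydroxy-4H-chromen-4-one (not isolated) | O=c1c(O)c(-c2ccc(O[Si](C(C)C)(C(C)C)C(C)C)c(OCc3ccccc3)c2)oc2cc(O)cc(O)c12 | intermediate
16 | 2-[3-(benzyloxy)-4-hydroxyphenyl]-3,5,7-trihydroxy-4H-chromen-4-one (3'-O-benzylquercetin) | O=c1c(O)c(-c2ccc(O)c(OCc3ccccc3)c2)oc2cc(O)cc(O)c12 | intermediate
17 | 2-[3-(benzyloxy)-4-(sulfooxy)phenyl]-5-hydroxy-4-oxo-4H-chromene-3,7-diyl bis(hydrogen sulfate) | O=c1c(OS(=O)(=O)O)c(-c2ccc(OS(=O)(=O)O)c(OCc3ccccc3)c2)oc2cc(OS(=O)(=O)O)cc(O)c12 | intermediate
18 | 2-[3-hydroxy-4-(sulfooxy)phenyl]-5-hydroxy-4-oxo-4H-chromene-3,7-diyl bis(hydrogen sulfate) (quercetin 3,4',7-trisulfate) | O=c1c(OS(=O)(=O)O)c(-c2ccc(OS(=O)(=O)O)c(O)c2)oc2cc(OS(=O)(=O)O)cc(O)c12 | target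

## Step count and least certain steps

Total step count: 9. Longest linear sequence: 9 steps (1 to 18); 9 and 11 enter as purchased materials.

**Step 6 (key step).** Three processes could spoil the annulation.
- Thermal stress above 220 °C may cause homolysis or migration of the benzyl aryl ether and transfer of the silyl group to the phenols of 11.
- The acyloxy group may interfere. A 1,2-benzoyl shift in the enediol form of 10 could isomerise it before ethanol is lost. The ortho hydroxyl of 13 could also displace benzoate in a 5-exo-tet closure instead of adding to the ketone.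
- A second annulation on ring A is possible if 11 is not in excess.

Simple acyl or silyl transfer between phenolic oxygens is harmless, since step 7 removes both groups.

Fallback: carry C3 through the annulation as C–H and oxidise it afterwards. Setting out from 8 and 11, the classical oxygen-free condensation under the same thermal conditions should give 2-{3-(benzyloxy)-4-[(triisopropylsilyl)oxy]phenyl}-5,7-dihydroxy-4H-chromen-4-one F1. MOMCl and NaH in DMF would then give 2-{3-(benzyloxy)-4-[(triisopropylsilyl)oxy]phenyl}-5,7-bis(methoxymethoxy)-4H-chromen-4-one F2. Dimethyldioxirane in acetone/CH2Cl2 at 0 °C should epoxidise C2=C3 to the racemic epoxide 1a-{3-(benzyloxy)-4-[(triisopropylsilyl)oxy]phenyl}-4,6-bis(methoxymethoxy)-1a,7a-dihydro-7H-oxireno[2,3-b]chromen-7-one F3. Catalytic p-TsOH would open it to 2-{3-(benzyloxy)-4-[(triisopropylsilyl)oxy]phenyl}-3-hydroxy-5,7-bis(methoxymethoxy)-4H-chromen-4-one F4. HCl in MeOH/THF would remove both acetals and return the route at 15, which is desilylated as in the second stage of step 7.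

**Step 5.** A second benzoyloxylation may occur because the product keeps an acidic hydrogen. The enolate may also attack the peroxide at its carbonyl carbon and be benzoylated instead of oxygenated. Radical decomposition of the peroxide is a further risk.

Fallback: replace electrophilic oxygen by carbenoid O–H insertion. Setting out from 8, diazo transfer with 4-acetamidobenzenesulfonyl azide and Et3N in MeCN should give ethyl 2-diazo-3-{3-(benzyloxy)-4-[(triisopropylsilyl)oxy]phenyl}-3-oxopropanoate F5. Catalytic Rh2(OAc)4 with benzoic acid in CH2Cl2 at rt should then insert the carbenoid into the acid O–H bond and return the route at 10.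

**Step 8.** Sulfation may stop short at the hindered, hydrogen-bonded O3 and give mixtures of di- and trisulfates. Forcing may begin to sulfate O5. Sulfate may be lost if the work-up turns acidic, and the polyanions are hard to separate.

Fallback: use protected sulfate diesters, which are neutral and can be purified on silica. Setting out from 16, 2,2,2-trichloroethyl chlorosulfate (3.3 equiv) with Et3N and DMAP in THF at 0 °C should give 2-{3-(benzyloxy)-4-[(2,2,2-trichloroethoxy)sulfonyloxy]phenyl}-5-hydroxy-4-oxo-4H-chromene-3,7-diyl bis(2,2,2-trichloroethyl) bis(sulfate) F6. Over- or under-sulfated material can be removed by chromatography at this stage. Zn and HCO2NH4 in MeOH would then cleave the three trichloroethyl groups reductively and return the route at 17 (as its ammonium salt).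

**Step 3.** Benzylic deprotonation followed by Wittig rearrangement may compete with exchange. Aryllithium 4 may be alkylated by the butyl bromide formed, or protonated before carboxylation.

Fallback: avoid the organolithium altogether. Setting out from 3, carbonylative coupling with potassium ethyl malonate should return the route directly at 8, bypassing 4 to 7 and step 4. Conditions would be Pd(OAc)2 and Xantphos, CO (1 atm), MgCl2 and Et3N in THF at 80 °C. No new compound arises on the way.

## Further compounds

F1 | step 6 | 2-{3-(benzyloxy)-4-[(triisopropylsilyl)oxy]phenyl}-5,7-dihydroxy-4H-chromen-4-one | O=c1cc(-c2ccc(O[Si](C(C)C)(C(C)C)C(C)C)c(OCc3ccccc3)c2)oc2cc(O)cc(O)c12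
F2 | step 6 | 2-{3-(benzyloxy)-4-[(triisopropylsilyl)oxy]phenyl}-5,7-bis(methoxymethoxy)-4H-chromen-4-one | COCOc1cc(OCOC)c2c(=O)cc(-c3ccc(O[Si](C(C)C)(C(C)C)C(C)C)c(OCc4ccccc4)c3)oc2c1
F3 | step 6 | 1a-{3-(benzyloxy)-4-[(triisopropylsilyl)oxy]phenyl}-4,6-bis(methoxymethoxy)-1a,7a-dihydro-7H-oxireno[2,3-b]chromen-7-one (racemic, cis-fused epoxide) | COCOc1cc(OCOC)c2c(c1)OC1(c3ccc(O[Si](C(C)C)(C(C)C)C(C)C)c(OCc4ccccc4)c3)OC1C2=O
F4 | step 6 | 2-{3-(benzyloxy)-4-[(triisopropylsilyl)oxy]phenyl}-3-hydroxy-5,7-bis(methoxymethoxy)-4H-chromen-4-one | COCOc1cc(OCOC)c2c(=O)c(O)c(-c3ccc(O[Si](C(C)C)(C(C)C)C(C)C)c(OCc4ccccc4)c3)oc2c1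
F5 | step 5 | ethyl 2-diazo-3-{3-(benzyloxy)-4-[(triisopropylsilyl)oxy]phenyl}-3-oxopropanoate | CCOC(=O)C(=[N+]=[N-])C(=O)c1ccc(O[Si](C(C)C)(C(C)C)C(C)C)c(OCc2ccccc2)c1
F6 | step 8 | 2-{3-(benzyloxy)-4-[(2,2,2-trichloroethoxy)sulfonyloxy]phenyl}-5-hydroxy-4-oxo-4H-chromene-3,7-diyl bis(2,2,2-trichloroethyl) bis(sulfate) | O=c1c(OS(=O)(=O)OCC(Cl)(Cl)Cl)c(-c2ccc(OS(=O)(=O)OCC(Cl)(Cl)Cl)c(OCc3ccccc3)c2)oc2cc(OS(=O)(=O)OCC(Cl)(Cl)Cl)cc(O)c12
F0 | step 3 | none | none
A1 | alternative 1 | 6-[(3Z)-4-(3-benzyloxy-4-methoxymethoxyphenyl)-3-(methoxymethoxy)-2-oxobut-3-en-1-yl]-4-hydroxy-2H-pyran-2-one | O=c1cc(O)cc(CC(=O)/C(OCOC)=C/c2ccc(OCOC)c(OCc3ccccc3)c2)o1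
A2 | alternative 1 | (Z)-3-(3-benzyloxy-4-methoxymethoxyphenyl)-2-(methoxymethoxy)-1-(2,4,6-trihydroxyphenyl)prop-2-en-1-one | COCO/C(C(=O)c1c(O)cc(O)cc1O)=C\c1ccc(OCOC)c(OCc2ccccc2)c1
A3 | alternative 2 | 2-[1-(3-benzyloxy-4-methoxymethoxyphenyl)-2-oxoethoxy]-4,6-bis(methoxymethoxy)benzaldehyde (racemic) | O=Cc1c(OCOC)cc(OCOC)cc1OC(C=O)c1ccc(OCOC)c(OCc2ccccc2)c1
A4 | alternative 2 | trans-2-(3-benzyloxy-4-methoxymethoxyphenyl)-3-hydroxy-5,7-bis(methoxymethoxy)chroman-4-one (racemic, 2R,3R drawn) | COCOc1ccc([C@@H]2[C@H](C(=O)c3c(O2)cc(OCOC)cc3OCOC)O)cc1OCc1ccccc1
A5 | alternative 3 | 1-[2,6-bis(benzyloxy)-4-(methoxymethoxy)phenyl]-3-(3-benzyloxy-4-methoxymethoxyphenyl)prop-2-yn-1-one | COCOc1cc(OCc2ccccc2)c(C(=O)C#Cc2ccc(OCOC)c(OCc3ccccc3)c2)c(OCc2ccccc2)c1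
A6 | alternative 3 | 5-benzyloxy-2-(3-benzyloxy-4-methoxymethoxyphenyl)-3-iodo-7-(methoxymethoxy)chromen-4-one | COCOc1cc(OCc2ccccc2)c2c(=O)c(I)c(-c3ccc(OCOC)c(OCc4ccccc4)c3)oc2c1
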